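**Strategy**

The flavan is disconnected at C2–C3 of the pyran ring and at the C4–aryl bond, exploiting the ortho placement of O1 and C4 on ring A. A racemic O-aryl O-acetyl acetal, which already joins O1 to C2 and carries a vinyl group (future C4 and C3), is ionised by a chiral confined Brønsted acid. The oxocarbenium ion closes onto the vinyl terminus (C2–C3), giving an O-alkylated ortho-quinone methide, the chroman-4-yl cation stabilised by O1 and the 7-oxygen, which the acylphloroglucinol captures at C4 trans to the C2 aryl group. One operation thus forms the pyran ring, both stereocentres and the C4–aryl bond; hydrogenolysis completes the synthesis.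

Key step: step 5

Remark: the target is the (2S,4R) isomer, in which the aryl groups at C2 and C4 are trans on the pyran ring.
Remark: 9-phenylnonanoic acid, 4-(benzyloxy)-2-hydroxybenzaldehyde and 4-(benzyloxy)benzoyl chloride are taken as purchasable compounds.

**Route**

Step 1
Reactants: 1 phloroglucinol; 2 9-phenylnonanoic acid
Product: 3 9-phenyl-1-(2,4,6-trihydroxyphenyl)nonan-1-one
Conditions: BF3·OEt2 (neat), 85 °C; aqueous work-up
Reagents that add atoms: none
Why: BF3-promoted Friedel–Crafts acylation of the very electron-rich triol by the free acid should stop at mono-acylation, because the chelated aryl ketone is deactivated; no stereocentre is formed.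

Step 2
Reactants: 4 4-(benzyloxy)-2-hydroxybenzaldehyde
Product: 5 5-(benzyloxy)-2-ethenylphenol
Conditions: Ph3PCH3Br (2.5 equiv), KOtBu (2.5 equiv), THF, 0 °C to rt
Reagents that add atoms: methyltriphenylphosphonium bromide, C[P+](c1ccccc1)(c1ccccc1)c1ccccc1.[Br-]
Why: Wittig methylenation with excess ylide tolerates the phenoxide and turns the aldehyde into the ortho vinyl group that becomes C4 and C3; the vinylphenol is kept cold and used at once to limit oligomerisation.

Step 3
Reactants: 5 5-(benzyloxy)-2-ethenylphenol; 6 4-(benzyloxy)benzoyl chloride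
Product: 7 5-(benzyloxy)-2-ethenylphenyl 4-(benzyloxy)benzoate
Conditions: Et3N, DMAP (cat.), CH2Cl2, 0 °C
Reagents that add atoms: none
Why: DMAP-catalysed O-acylation of the phenol (nucleophilic acyl substitution) installs the O1–C2 link at the ester oxidation level without touching the styrene.

Step 4
Reactants: 7 5-(benzyloxy)-2-ethenylphenyl 4-(benzyloxy)benzoate
Product: 9 [4-(benzyloxy)phenyl][5-(benzyloxy)-2-ethenylphenoxy]methyl acetate (racemic), via aluminium hemiacetal alkoxide 8 (not isolated)
Conditions: DIBAL-H (i-Bu2AlH), CH2Cl2, −78 °C; then pyridine, DMAP, Ac2O, −78 to 0 °C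
Reagents that add atoms: acetic anhydride, CC(=O)OC(C)=O
Why: Reductive acetylation of an ester (DIBAL-H reduction to the tetrahedral aluminium alkoxide, which should persist at −78 °C, then O-acetylation in the flask) should give the alpha-acetoxy ether as a racemate whose stereocentre is erased in the next step; the product is purified on Et3N-deactivated silica.

Step 5
Reactants: 9 [4-(benzyloxy)phenyl][5-(benzyloxy)-2-ethenylphenoxy]methyl acetate (racemic); 3 9-phenyl-1-(2,4,6-trihydroxyphenyl)nonan-1-one
Product: 11 1-{3-[(2S,4R)-7-(benzyloxy)-2-[4-(benzyloxy)phenyl]-3,4-dihydro-2H-chromen-4-yl]-2,4,6-trihydroxyphenyl}-9-phenylnonan-1-one, via 4-acetoxyflavan epimers 10 (not isolated)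
Conditions: chiral imidodiphosphorimidate acid HN[P(=NSO2CF3)(O2C20H10Ar2)]2, Ar = 3,5-(CF3)2C6H3 (5 mol%, the enantiomer that gives (2S)-10), CH2Cl2, −78 °C; then 3 (2 equiv), −78 to −30 °C
Reagents that add atoms: none
Why: Proposed new method: the chiral acid protonates the acetoxy group of 9 and expels acetic acid (a far better nucleofuge than the aryloxide, so only the O-aryl oxocarbenium ion forms, and both enantiomers of 9 converge on this one planar (E)-cation held as a contact ion pair by the confined chiral anion); the vinyl CH2 then attacks C2, which forms C2–C3 and closes the pyran ring in a 6-endo-trig cation–olefin (Prins) cyclisation, equally a cationic oxa-6π closure of the C2=O1–C8a=C4a–C4=C3 array. The closest known reaction types are the catalytic asymmetric Prins cyclisation of oxocarbenium ions paired with imidodiphosphorimidate anions, the Prins cyclisation of alpha-acetoxy ethers and the acid-mediated C4-arylation of flavan-4-yl cations by phloroglucinols; their merger on an O-aryl oxocarbenium ion with a styrene terminator and arene capture is new. C2 is set in the C–C bond-forming step by the chiral anion, which blocks one face of the oxocarbenium ion; the sense of induction cannot be predicted with certainty, so the enantiomer of the acid that delivers the (2S) series is fixed in a first screen. The closure leaves the chroman-4-yl cation (an O-alkylated ortho-quinone methide stabilised by O1 and the para 7-benzyloxy group), which acetic acid traps reversibly as the epimeric acetates 10; when 3 is added both epimers re-ionise to the same cation and the arene adds axially to its half-chair anti to the pseudo-equatorial C2 aryl group, so C4 is set by C2 as 2,4-trans. The step needs 6-endo regioselectivity, secured because only attack by the CH2 terminus gives a cation stabilised by ring A, and chemoselectivity for closure over intermolecular capture, secured by the ortho tether and by adding 3 only after 9 is consumed; C-alkylation of 3 prevails because O-alkylation is reversible under acid and its two free ring carbons are equivalent.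

Step 6
Reactants: 11 1-{3-[(2S,4R)-7-(benzyloxy)-2-[4-(benzyloxy)phenyl]-3,4-dihydro-2H-chromen-4-yl]-2,4,6-trihydroxyphenyl}-9-phenylnonan-1-one
Product: 12 (+)-myristinin D
Conditions: H2 (1 atm), Pd/C (10% palladium on carbon), EtOAc–MeOH, rt
Reagents that add atoms: none
Why: Hydrogenolysis of the two aryl benzyl ethers should be much faster than cleavage of the cyclic benzylic C2–O1 ether or reduction of the chelated aryl ketone, so both stereocentres stay untouched.

**Compound list**

1 | phloroglucinol (benzene-1,3,5-triol) | Oc1cc(O)cc(O)c1 | starting material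
2 | 9-phenylnonanoic acid | OC(=O)CCCCCCCCc1ccccc1 | starting material
3 | 9-phenyl-1-(2,4,6-trihydroxyphenyl)nonan-1-one | O=C(CCCCCCCCc1ccccc1)c1c(O)cc(O)cc1O | intermediate
4 | 4-(benzyloxy)-2-hydroxybenzaldehyde | O=Cc1ccc(OCc2ccccc2)cc1O | starting material
5 | 5-(benzyloxy)-2-ethenylphenol | C=Cc1ccc(OCc2ccccc2)cc1O | intermediate
6 | 4-(benzyloxy)benzoyl chloride | O=C(Cl)c1ccc(OCc2ccccc2)cc1 | starting material
7 | 5-(benzyloxy)-2-ethenylphenyl 4-(benzyloxy)benzoate | C=Cc1ccc(OCc2ccccc2)cc1OC(=O)c1ccc(OCc2ccccc2)cc1 | intermediate
8 | diisobutylaluminium alkoxide of [4-(benzyloxy)phenyl][5-(benzyloxy)-2-ethenylphenoxy]methanol (aluminium hemiacetal alkoxide, not isolated) | C=Cc1ccc(OCc2ccccc2)cc1OC(O[Al](CC(C)C)CC(C)C)c1ccc(OCc2ccccc2)cc1 | intermediate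
9 | [4-(benzyloxy)phenyl][5-(benzyloxy)-2-ethenylphenoxy]methyl acetate, racemic | C=Cc1ccc(OCc2ccccc2)cc1OC(OC(C)=O)c1ccc(OCc2ccccc2)cc1 | intermediate
10 | (2S)-7-(benzyloxy)-2-[4-(benzyloxy)phenyl]-3,4-dihydro-2H-chromen-4-yl acetate, both C4 epimers (not isolated) | CC(=O)OC1C[C@@H](c2ccc(OCc3ccccc3)cc2)Oc2cc(OCc3ccccc3)ccc21 | intermediate
11 | 1-{3-[(2S,4R)-7-(benzyloxy)-2-[4-(benzyloxy)phenyl]-3,4-dihydro-2H-chromen-4-yl]-2,4,6-trihydroxyphenyl}-9-phenylnonan-1-one (2,4-trans) | O=C(CCCCCCCCc1ccccc1)c1c(O)cc(O)c([C@@H]2C[C@@H](c3ccc(OCc4ccccc4)cc3)Oc3cc(OCc4ccccc4)ccc32)c1O | intermediate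
12 | (+)-myristinin D, 1-{2,4,6-trihydroxy-3-[(2S,4R)-7-hydroxy-2-(4-hydroxyphenyl)-3,4-dihydro-2H-chromen-4-yl]phenyl}-9-phenylnonan-1-one | O=C(CCCCCCCCc1ccccc1)c1c(O)cc(O)c([C@@H]2C[C@@H](c3ccc(O)cc3)Oc3cc(O)ccc32)c1O | target

**Step count**

Total steps: 6. Longest linear sequence: 5 steps (steps 2, 3, 4, 5, 6); step 1 supplies the arene partner convergently.

**Steps most likely to fail**

Step 5 (labelled as a proposed new method). The chiral anion may discriminate the two faces of the oxocarbenium ion poorly, or ionisation promoted by the liberated acetic acid may run as a racemic background process. The fallback sets out from 9 and comes back at 11. It keeps the C2–C3 ring closure but sets C2 by a dynamic kinetic resolution with known reactions: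
- Treating 9 with BF3·OEt2 and AcOH in CH2Cl2 at −78 °C (Prins cyclisation of an alpha-acetoxy ether with acetate capture) should give racemic 7-(benzyloxy)-2-[4-(benzyloxy)phenyl]-3,4-dihydro-2H-chromen-4-yl acetate F1.
- Methanolysis (K2CO3, MeOH, 0 °C) should give racemic 7-(benzyloxy)-2-[4-(benzyloxy)phenyl]-3,4-dihydro-2H-chromen-4-ol F2.
- Oxidation with Dess–Martin periodinane in CH2Cl2 should give racemic 7-(benzyloxy)-2-[4-(benzyloxy)phenyl]-2,3-dihydro-4H-chromen-4-one F3.
- Asymmetric transfer hydrogenation with RuCl[(S,S)-TsDPEN](p-cymene) (TsDPEN = N-tosyl-1,2-diphenylethylenediamine), HCO2H and DBU in MeCN at 40 °C follows. The flavanone racemises at C2 by reversible retro-oxa-Michael opening under these conditions, so both enantiomers should be funnelled into (2S,4S)-7-(benzyloxy)-2-[4-(benzyloxy)phenyl]-3,4-dihydro-2H-chromen-4-ol F4. The (S,S) ligand is the one expected from the usual model for aryl ketones.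
- Ionisation of F4 with CF3CO2H in CH2Cl2 at −20 °C in the presence of 3 should then give 11 by the same trans-selective capture of the chroman-4-yl cation.

Step 4. The tetrahedral aluminium intermediate may collapse to aldehyde and aryloxide before it is acetylated, which leads to over-reduction, and the product may ionise during purification. The fallback sets out from 5 and comes back at 9, bringing in the acetal carbon at the aldehyde oxidation level. 4-(Benzyloxy)benzaldehyde and acetyl chloride (ZnCl2 cat., CH2Cl2, −20 °C) should give chloro[4-(benzyloxy)phenyl]methyl acetate F5. F5 is used without purification to O-alkylate the caesium phenoxide of 5 (Cs2CO3, MeCN, −20 °C), giving 9.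

Step 6. Hydrogenolysis may go too far, opening the benzylic C2–O1 bond of the pyran ring or reducing the aryl ketone. The fallback sets out from 11 and comes back at 12. The benzyl ethers are removed without hydrogen by BCl3 with pentamethylbenzene as cation scavenger in CH2Cl2 at −78 °C, a Lewis-acid dealkylation. New compounds on the way: none F0.

**Further compounds**

F1 | step 5 | racemic 7-(benzyloxy)-2-[4-(benzyloxy)phenyl]-3,4-dihydro-2H-chromen-4-yl acetate | CC(=O)OC1CC(c2ccc(OCc3ccccc3)cc2)Oc2cc(OCc3ccccc3)ccc21
F2 | step 5 | racemic 7-(benzyloxy)-2-[4-(benzyloxy)phenyl]-3,4-dihydro-2H-chromen-4-ol | OC1CC(c2ccc(OCc3ccccc3)cc2)Oc2cc(OCc3ccccc3)ccc21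
F3 | step 5 | racemic 7-(benzyloxy)-2-[4-(benzyloxy)phenyl]-2,3-dihydro-4H-chromen-4-one | O=C1CC(c2ccc(OCc3ccccc3)cc2)Oc2cc(OCc3ccccc3)ccc21
F4 | step 5 | (2S,4S)-7-(benzyloxy)-2-[4-(benzyloxy)phenyl]-3,4-dihydro-2H-chromen-4-ol | O[C@H]1C[C@@H](c2ccc(OCc3ccccc3)cc2)Oc2cc(OCc3ccccc3)ccc21
F5 | step 4 | chloro[4-(benzyloxy)phenyl]methyl acetate | CC(=O)OC(Cl)c1ccc(OCc2ccccc2)cc1
F0 | step 6 | none | none
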